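**Retrosynthetic overview**

1. Cyclohexene locants: C1 = CH–C(=O)Ar, C2 = CH2, C3 = CH=, C4 = =C(homoprenyl), C5 = CH2, C6 = CHPh. Target ⇒ MOM removal and Negishi coupling at C4 ⇒ cyclohexenyl nonaflate 14 plus homoprenyl bromide 15.
2. 14 ⇒ two-carbon ring expansion (4→6) of the silyloxy(vinyl)cyclobutyl aryl ketone 10. A temporary transannular C1–C4 bond defines the four-membered ring C1–C6–C5–C4, and C2–C3 wait as a vinyl group on C4.
3. Enabling feature: C1 is the enolisable α-carbon of the aryl ketone and lies 1,4 to the substituted alkene carbon C4. With oxygen on C4, the unit O–C4–C1–C(=O)Ar is an aldol locked in a strained cyclobutane. Retro-aldol cleavage frees a C1 enolate and a C4 vinyl ketone, which re-close from C1 to C2.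
4. Only C6 cannot epimerise, and it is set by desymmetrising deprotonation of prochiral 3-phenylcyclobutanone 4. C4 is erased and C1 relaxes to trans, so all diastereomers of 10 converge on one product.
5. 10 ⇒ 4 + aldehyde 3 (from 1) + vinyl Grignard. Both arenes and the cyclobutane are bought; the cyclohexene is the only ring that is made (step 6).

Key step: step 6

The route is written for the amide enantiomer that removes the enantiotopic proton leading to the (R)-enolate 5. Both enantiomers of the amine are equally available.

**Route**

Step 1
Reactants: 1 2,4,6-trihydroxybenzaldehyde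
Product: 2 2-hydroxy-4,6-bis(methoxymethoxy)benzaldehyde
Conditions: MOMCl (2.1 equiv), iPr2NEt, CH2Cl2, 0 °C → rt
Reagents that add atoms: chloromethyl methyl ether, COCCl
Why: This is a Williamson-type O-alkylation (MOM protection) in which the hydroxyl hydrogen-bonded to the formyl oxygen is the least nucleophilic, so two equivalents of MOMCl with a mild amine base should take the 4-OH and one of the two equivalent ortho-OH groups and leave the chelated one free.

Step 2
Reactants: 2 2-hydroxy-4,6-bis(methoxymethoxy)benzaldehyde
Product: 3 2-methoxy-4,6-bis(methoxymethoxy)benzaldehyde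
Conditions: MeI, K2CO3, acetone, reflux
Reagents that add atoms: iodomethane, CI
Why: This is a Williamson ether synthesis in which carbonate in hot acetone breaks the chelate and the single free phenol is O-methylated, fixing the 2-OMe/4,6-di-O-protected pattern of the target arene.

Step 3
Reactants: 4 3-phenylcyclobutan-1-one; 3 2-methoxy-4,6-bis(methoxymethoxy)benzaldehyde
Product: 7 (2R,3R)-1-ethenyl-2-{hydroxy[2-methoxy-4,6-bis(methoxymethoxy)phenyl]methyl}-3-phenylcyclobutan-1-ol (epimers at ring C1 and at the benzylic carbinol carbon are carried on together), via lithium enolate 5 (not isolated), via lithium aldolate 6 (not isolated)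
Conditions: C2-symmetric bis(1-phenylethyl)amine (the enantiomer that furnishes (R)-5), n-BuLi, LiCl, THF, −78 °C; 4, −100 °C; 3, −78 °C; CH2=CHMgBr (3 equiv), −78 → −40 °C; aq NH4Cl
Reagents that add atoms: vinylmagnesium bromide, C=C[Mg]Br
Why: Enantioselective deprotonation of a prochiral 3-substituted cyclobutanone by a C2-symmetric chiral lithium amide sets the only non-epimerisable stereocentre (CHPh, R), the aldol addition occurs anti to phenyl, and the strained, chelated cyclobutanone carbonyl of the aldolate should take up the Grignard reagent by 1,2-addition faster than it enolises or reverts, while the configurations of the two carbinol carbons do not matter because both are erased later.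

Step 4
Reactants: 7 vinyl diol
Product: 9 [(1R,4R)-2-ethenyl-4-phenyl-2-(trimethylsilyloxy)cyclobutyl][2-methoxy-4,6-bis(methoxymethoxy)phenyl]methanol, via bis-TMS ether 8 (not isolated)
Conditions: 1-(trimethylsilyl)imidazole (4 equiv), CH2Cl2, rt; then K2CO3 (0.1 equiv), MeOH, 0 °C
Reagents that add atoms: 1-(trimethylsilyl)imidazole, C[Si](C)(C)n1ccnc1
Why: Exhaustive silylation with a neutral silyl donor followed by base-catalysed methanolysis exploits the faster cleavage of secondary over tertiary TMS ethers, so the tertiary cyclobutanol stays masked (the free β-hydroxy ketone would fragment on its own) and no acid reaches the ionisable electron-rich benzylic carbinol.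

Step 5
Reactants: 9 mono-TMS alcohol
Product: 10 [(1S,4R)-2-ethenyl-4-phenyl-2-(trimethylsilyloxy)cyclobutyl][2-methoxy-4,6-bis(methoxymethoxy)phenyl]methanone (any mixture of epimers at ring C1 and C2 is used)
Conditions: Dess–Martin periodinane, pyridine, CH2Cl2, 0 °C
Reagents that add atoms: none
Why: Dess–Martin oxidation under pyridine buffer should convert the hindered benzylic alcohol into the aryl ketone without touching the silyl ether, the MOM groups or the vinyl group, which completes the latent aldol array, and epimerisation α to the new ketone is of no consequence.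

Step 6
Reactants: 10 silyloxy(vinyl)cyclobutyl aryl ketone
Product: 14 (4R,5R)-4-[2-methoxy-4,6-bis(methoxymethoxy)benzoyl]-5-phenylcyclohex-1-en-1-yl nonafluorobutane-1-sulfonate, via cyclobutanolate 11 (not isolated), via ring-opened enolate 12 (not isolated), via cyclohexenolate 13 (not isolated)
Conditions: C4F9SO2F (1.3 equiv), TBAT (10 mol %), THF, −40 → 0 °C
Reagents that add atoms: nonafluorobutane-1-sulfonyl fluoride, O=S(=O)(F)C(F)(F)C(F)(F)C(F)(F)C(F)(F)F
Why: Proposed new method: fluoride removes the silyl group, the cyclobutanolate 11 undergoes strain-driven retro-aldol cleavage of C1–C4 (the fragmentation half of a de Mayo reaction) to the aryl-ketone enolate 12 that carries a vinyl ketone, 12 closes by intramolecular Michael addition of C1 to the vinyl terminus C2 (the second half of a sequential double Michael reaction), and the cyclohexenolate 13 is O-sulfonylated by the sulfonyl fluoride, which releases the fluoride that carries the chain (as in the fluoride-catalysed conversion of silyl enol ethers into alkenyl nonaflates). These three reaction types are each well documented on their own, and what is new is their concatenation into a net 1,3-shift that enlarges the ring C1–C6–C5–C4 by the two vinyl carbons to the six-membered ring. The only ring closure is 6-(enolexo)-endo-trig on the s-trans enone. The new stereocentre C1 is controlled by C6, because a chair-like transition state with phenyl and aroyl equatorial gives the trans isomer, which is also the thermodynamic one, so every C1/C4 diastereomer of 10 converges on one product and any cis material is drained by epimerisation at the enolisable C1. The step needs cleavage of C1–C4 only (the sole ring bond that is both attached to the oxide carbon and α to a carbonyl), ring closure faster than proton transfer or retro-Michael loss of C6 (secured by intramolecular attack on an unhindered, very reactive vinyl ketone at or below 0 °C), and trapping of the enolate where it is born (secured by having the sulfonyl fluoride present from the start), which fixes the double bond at C3=C4.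

Step 7
Reactants: 14 cyclohexenyl nonaflate; 15 5-bromo-2-methylpent-2-ene
Product: 17 [(1R,6R)-4-(4-methylpent-3-en-1-yl)-6-phenylcyclohex-3-en-1-yl][2-methoxy-4,6-bis(methoxymethoxy)phenyl]methanone, via homoprenylzinc bromide 16 (not isolated)
Conditions: 15, Zn dust, LiCl, THF, 50 °C; then 14, Pd(dppf)Cl2 (5 mol %), THF, rt → 50 °C
Reagents that add atoms: none
Why: In this Negishi sp2–sp3 cross-coupling the LiCl-assisted zinc insertion gives a primary alkylzinc that tolerates the hindered ketone, and the wide-bite-angle dppf–palladium catalyst should couple it with the alkenyl nonaflate with retention of the double-bond position and with reductive elimination faster than β-hydride elimination.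

Step 8
Reactants: 17 bis-MOM ether
Product: 18 (2,4-dihydroxy-6-methoxyphenyl)[(1R,6R)-4-(4-methylpent-3-en-1-yl)-6-phenylcyclohex-3-en-1-yl]methanone
Conditions: 3 M aq HCl (cat.), MeOH, 45 °C
Reagents that add atoms: none
Why: Acid-catalysed acetal exchange with methanol removes both MOM groups (the ortho one assisted by hydrogen bonding to the ketone) under conditions that non-conjugated trisubstituted alkenes remote from the phenols should tolerate, and reversible enolisation can only reinforce the trans (1R,6R) arrangement.

**Compound list**

1 | 2,4,6-trihydroxybenzaldehyde | O=Cc1c(O)cc(O)cc1O | starting material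
2 | 2-hydroxy-4,6-bis(methoxymethoxy)benzaldehyde | O=Cc1c(O)cc(OCOC)cc1OCOC | intermediate
3 | 2-methoxy-4,6-bis(methoxymethoxy)benzaldehyde | O=Cc1c(OC)cc(OCOC)cc1OCOC | intermediate
4 | 3-phenylcyclobutan-1-one | O=C1CC(c2ccccc2)C1 | starting material
5 | lithium (3R)-3-phenylcyclobut-1-en-1-olate | [Li+].[O-]C1=C[C@H](c2ccccc2)C1 | intermediate
6 | lithium aldolate of (2R,3R)-2-{hydroxy[2-methoxy-4,6-bis(methoxymethoxy)phenyl]methyl}-3-phenylcyclobutan-1-one | O=C1C[C@@H](c2ccccc2)[C@@H]1C([O-])c1c(OC)cc(OCOC)cc1OCOC.[Li+] | intermediate
7 | (2R,3R)-1-ethenyl-2-{hydroxy[2-methoxy-4,6-bis(methoxymethoxy)phenyl]methyl}-3-phenylcyclobutan-1-ol | C=CC1(O)C[C@@H](c2ccccc2)[C@@H]1C(O)c1c(OC)cc(OCOC)cc1OCOC | intermediate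
8 | bis(trimethylsilyl) ether of 7 | C=CC1(O[Si](C)(C)C)C[C@@H](c2ccccc2)[C@@H]1C(O[Si](C)(C)C)c1c(OC)cc(OCOC)cc1OCOC | intermediate
9 | [(1R,4R)-2-ethenyl-4-phenyl-2-(trimethylsilyloxy)cyclobutyl][2-methoxy-4,6-bis(methoxymethoxy)phenyl]methanol | C=CC1(O[Si](C)(C)C)C[C@@H](c2ccccc2)[C@@H]1C(O)c1c(OC)cc(OCOC)cc1OCOC | intermediate
10 | [(1S,4R)-2-ethenyl-4-phenyl-2-(trimethylsilyloxy)cyclobutyl][2-methoxy-4,6-bis(methoxymethoxy)phenyl]methanone | C=CC1(O[Si](C)(C)C)C[C@@H](c2ccccc2)[C@@H]1C(=O)c1c(OC)cc(OCOC)cc1OCOC | intermediate
11 | tetrabutylammonium 2-aroyl-1-ethenyl-3-phenylcyclobutan-1-olate | C=CC1([O-])C[C@@H](c2ccccc2)[C@@H]1C(=O)c1c(OC)cc(OCOC)cc1OCOC.CCCC[N+](CCCC)(CCCC)CCCC | intermediate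
12 | tetrabutylammonium enolate of (3R)-1-aryl-3-phenylhept-6-ene-1,5-dione (C1 enolate) | C=CC(=O)C[C@@H](c1ccccc1)C=C([O-])c1c(OC)cc(OCOC)cc1OCOC.CCCC[N+](CCCC)(CCCC)CCCC | intermediate
13 | tetrabutylammonium (4R,5R)-4-aroyl-5-phenylcyclohex-1-en-1-olate | [O-]C1=CC[C@@H](C(=O)c2c(OC)cc(OCOC)cc2OCOC)[C@H](c2ccccc2)C1.CCCC[N+](CCCC)(CCCC)CCCC | intermediate
14 | (4R,5R)-4-[2-methoxy-4,6-bis(methoxymethoxy)benzoyl]-5-phenylcyclohex-1-en-1-yl nonafluorobutane-1-sulfonate | O=S(=O)(OC1=CC[C@@H](C(=O)c2c(OC)cc(OCOC)cc2OCOC)[C@H](c2ccccc2)C1)C(F)(F)C(F)(F)C(F)(F)C(F)(F)F | intermediate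
15 | 5-bromo-2-methylpent-2-ene | CC(C)=CCCBr | starting material
16 | (4-methylpent-3-en-1-yl)zinc bromide | CC(C)=CCC[Zn]Br | intermediate
17 | [(1R,6R)-4-(4-methylpent-3-en-1-yl)-6-phenylcyclohex-3-en-1-yl][2-methoxy-4,6-bis(methoxymethoxy)phenyl]methanone | CC(C)=CCCC1=CC[C@@H](C(=O)c2c(OC)cc(OCOC)cc2OCOC)[C@H](c2ccccc2)C1 | intermediate
18 | (2,4-dihydroxy-6-methoxyphenyl)[(1R,6R)-4-(4-methylpent-3-en-1-yl)-6-phenylcyclohex-3-en-1-yl]methanone | COc1cc(O)cc(O)c1C(=O)[C@@H]1CC=C(CCC=C(C)C)C[C@H]1c1ccccc1 | target

**Step count and risks**

Total step count: 8. Longest linear sequence: 8 (steps 1 to 8, starting from 1; 6 steps from 4).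

Steps most likely to fail:

Step 6 (the labelled step). Proton transfer between enolate sites before ring closure or before O-sulfonylation would blur the position of the double bond. Premature O-sulfonylation of the ring-opened enolate or retro-Michael fragmentation would cost material or erode the configuration at C6. The fallback sets out from 10 and replaces the anionic cascade by two known operations. Catalytic Tf2NH (or TMSOTf) in CH2Cl2 at −78 °C ionises the donor–acceptor cyclobutane at C1–C4. The silyloxocarbenium/enol pair then re-closes by an intramolecular Mukaiyama–Michael addition, which is the known acid-induced isomerisation of 1-silyloxy-1-vinylcyclobutyl ketones to the formal Diels–Alder adducts. This still enlarges the four-membered ring to the six-membered one but involves no free enolate. It gives the silyl enol ether {(1R,6R)-6-phenyl-4-[(trimethylsilyl)oxy]cyclohex-3-en-1-yl}[2-methoxy-4,6-bis(methoxymethoxy)phenyl]methanone F1. F1 is then converted with C4F9SO2F and catalytic fluoride into 14, where the route is rejoined.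

Step 3. Possible failures are poor discrimination of the enantiotopic protons under external quench, self-condensation of the cyclobutanone enolate, or reversal of the aldol addition before the Grignard reagent has added. The fallback sets out from 4. Deprotonation by the same amide with TMSCl present as internal quench, the protocol documented for 3-substituted cyclobutanones, gives trimethyl{[(3R)-3-phenylcyclobut-1-en-1-yl]oxy}silane F2. F2 can be isolated and its enantiomeric purity checked. MeLi in THF then liberates the amine-free lithium enolate, so the route is rejoined at 5.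

Step 4. The rate difference in methanolysis may be too small, so that the tertiary silyl ether is lost together with the secondary one. The fallback sets out from isolated 8 and replaces hydrolytic discrimination by electronic discrimination. DDQ in wet CH2Cl2 at 0 °C abstracts hydride only from the trialkoxy-substituted benzylic position, and the resulting silyloxocarbenium ion loses its silyl group. The route is rejoined directly at 10, bypassing 9 and step 5. This fallback makes no new compound (F0).

**Further compounds**

F1 | step 6 | {(1R,6R)-6-phenyl-4-[(trimethylsilyl)oxy]cyclohex-3-en-1-yl}[2-methoxy-4,6-bis(methoxymethoxy)phenyl]methanone | C[Si](C)(C)OC1=CC[C@@H](C(=O)c2c(OC)cc(OCOC)cc2OCOC)[C@H](c2ccccc2)C1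
F2 | step 3 | trimethyl{[(3R)-3-phenylcyclobut-1-en-1-yl]oxy}silane | C[Si](C)(C)OC1=C[C@H](c2ccccc2)C1
F0 | step 4 | none | none
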